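**Retrosynthetic overview** (germacrane numbering: lactone C12(=O)–O–C6, C7–C11(=C13), ester on C8, oxirane C1–C10)
1. Target ⇒ peracid epoxidation of the 1(10)-olefin, after Mitsunobu esterification (inversion at C8) of the macrocyclic 8S-alcohol 18 with (2S,3S)-epoxyangelic acid 22 (Sharpless epoxidation route from angelic acid).
2. Key disconnection C7–C8: an intramolecular allylchromium addition in which C7, normally the electrophilic β-carbon of the butenolide, is the nucleophile toward the C8 aldehyde (16 → 18). It forms the ten-membered ring, C7, C8 and the α-methylene lactone in one step.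
3. 3-(Bromomethyl)butenolide ⇐ Pd carbonylative lactonisation of a Z-iodoallylic alcohol ⇐ directed hydroalumination/iodination ⇐ Zn–ProPhenol alkynylation of enal 8 (sets C6).
4. C8 enters as a formyl anion (2-lithio-1,3-dithiane) on the allylic bromide obtained by SeO2 oxidation of neryl acetate, which supplies the 4Z and 1(10)E olefins.
5. Ring order: butenolide (step 7) → ten-membered carbocycle (step 10) → side-chain oxirane attached (step 14) → 1,10-oxirane (step 15).

Assumption: the (S,S)-ProPhenol–zinc catalyst transfers the alkynyl group to the Si face of enal 8 (giving 6R); if the sense is the opposite for this substrate, the (R,R)-ligand is used and nothing else changes.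

**Route**

Step 1
Reactants: 1 neryl acetate, (2Z)-3,7-dimethylocta-2,6-dien-1-yl acetate
Product: 2 (2Z,6E)-8-hydroxy-3,7-dimethylocta-2,6-dien-1-yl acetate
Conditions: SeO2 (0.3 equiv), t-BuOOH (3 equiv), salicylic acid (0.1 equiv), CH2Cl2, 23 °C
Reagents that add atoms: tert-butyl hydroperoxide CC(C)(C)OO (oxygen relayed by selenium dioxide O=[Se]=O)
Why: Riley/Sharpless allylic oxidation (ene reaction, then [2,3]-shift) hydroxylates only the E-methyl of the electron-rich terminal olefin, which fixes the 1(10)E geometry; the acetate-deactivated 2,3-olefin is untouched.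

Step 2
Reactants: 2 (2Z,6E)-8-hydroxy-3,7-dimethylocta-2,6-dien-1-yl acetate
Product: 3 (2Z,6E)-8-bromo-3,7-dimethylocta-2,6-dien-1-yl acetate
Conditions: PBr3 (0.4 equiv), Et2O, −10 °C
Reagents that add atoms: phosphorus tribromide BrP(Br)Br
Why: SN2 bromination of a primary allylic alcohol at low temperature proceeds without allylic transposition or E/Z loss.

Step 3
Reactants: 3 (2Z,6E)-8-bromo-3,7-dimethylocta-2,6-dien-1-yl acetate; 4 1,3-dithiane
Product: 7 (2Z,6E)-8-(1,3-dithian-2-yl)-3,7-dimethylocta-2,6-dien-1-ol, via 2-lithio-1,3-dithiane 5 (not isolated), via dithianyl acetate 6 (not isolated)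
Conditions: 4 (2.2 equiv), n-BuLi, THF, −30 °C; then 3, −78 °C; then MeOH, K2CO3 (cat.), 23 °C
Reagents that add atoms: none
Why: Corey–Seebach alkylation, in which the formyl anion equivalent displaces the primary allylic bromide by SN2 at C9 and brings in C8 as a masked aldehyde; methanolysis removes the acetate in the same pot, so any acetate cleavage by the lithio reagent also leads to 7.

Step 4
Reactants: 7 (2Z,6E)-8-(1,3-dithian-2-yl)-3,7-dimethylocta-2,6-dien-1-ol
Product: 8 (2Z,6E)-8-(1,3-dithian-2-yl)-3,7-dimethylocta-2,6-dienal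
Conditions: active MnO2 (15 equiv), CH2Cl2, 23 °C
Reagents that add atoms: none
Why: Heterogeneous MnO2 oxidation of an allylic alcohol is neutral, so the Z-enal does not isomerise and the dithiane survives.

Step 5
Reactants: 8 (2Z,6E)-8-(1,3-dithian-2-yl)-3,7-dimethylocta-2,6-dienal; 9 tert-butyldimethyl(prop-2-yn-1-yloxy)silane
Product: 11 (4R,5Z,9E)-1-[(tert-butyldimethylsilyl)oxy]-11-(1,3-dithian-2-yl)-6,10-dimethylundeca-5,9-dien-2-yn-4-ol, via alkynylzinc 10 (not isolated)
Conditions: 9 (3 equiv), Me2Zn (3 equiv), (S,S)-ProPhenol (10 mol%), Ph3PO (20 mol%), toluene, 4 °C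
Reagents that add atoms: none
Why: Trost Zn–ProPhenol asymmetric alkynylation, in which the dinuclear zinc catalyst adds the alkynyl group 1,2 to the Si face of the enal and so sets C6 as R.

Step 6
Reactants: 11 (4R,5Z,9E)-1-[(tert-butyldimethylsilyl)oxy]-11-(1,3-dithian-2-yl)-6,10-dimethylundeca-5,9-dien-2-yn-4-ol
Product: 13 (2Z,4R,5Z,9E)-1-[(tert-butyldimethylsilyl)oxy]-11-(1,3-dithian-2-yl)-2-iodo-6,10-dimethylundeca-2,5,9-trien-4-ol, via alkenylaluminate 12 (not isolated)
Conditions: NaAlH2(OCH2CH2OMe)2 (1.6 equiv), THF, 0 to 23 °C; then I2, −78 °C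
Reagents that add atoms: iodine II
Why: Hydroxyl-directed trans-hydroalumination puts H on C7 and Al on C11 through a five-membered oxa-aluminacycle (the silyl ether oxygen does not direct), and iododealumination with retention gives the Z-iodoalkene with iodine cis to the carbinol; C6 is untouched.

Step 7
Reactants: 13 (2Z,4R,5Z,9E)-1-[(tert-butyldimethylsilyl)oxy]-11-(1,3-dithian-2-yl)-2-iodo-6,10-dimethylundeca-2,5,9-trien-4-ol
Product: 14 (5R)-3-{[(tert-butyldimethylsilyl)oxy]methyl}-5-[(1Z,5E)-7-(1,3-dithian-2-yl)-2,6-dimethylhepta-1,5-dien-1-yl]furan-2(5H)-one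
Conditions: PdCl2(PPh3)2 (5 mol%), CO (1 atm), K2CO3 (2 equiv), THF, 40 °C
Reagents that add atoms: carbon monoxide [C-]#[O+]
Why: Palladium-catalysed carbonylative lactonisation (oxidative addition of zerovalent palladium into C–I, CO insertion, capture of the acylpalladium by the cis hydroxyl) closes the butenolide and supplies C12 with C6 retained.

Step 8
Reactants: 14 (5R)-3-{[(tert-butyldimethylsilyl)oxy]methyl}-5-[(1Z,5E)-7-(1,3-dithian-2-yl)-2,6-dimethylhepta-1,5-dien-1-yl]furan-2(5H)-one
Product: 15 (5R)-3-(bromomethyl)-5-[(1Z,5E)-7-(1,3-dithian-2-yl)-2,6-dimethylhepta-1,5-dien-1-yl]furan-2(5H)-one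
Conditions: Ph3PBr2 (1.2 equiv), CH2Cl2, 0 to 23 °C
Reagents that add atoms: dibromotriphenylphosphorane BrP(Br)(c1ccccc1)(c1ccccc1)c1ccccc1
Why: Appel-type direct conversion of a silyl ether into a bromide; the bromophosphonium activates the ether oxygen and bromide displaces at the primary allylic carbon, giving the allylic bromide in one operation.

Step 9
Reactants: 15 (5R)-3-(bromomethyl)-5-[(1Z,5E)-7-(1,3-dithian-2-yl)-2,6-dimethylhepta-1,5-dien-1-yl]furan-2(5H)-one
Product: 16 (3E,7Z)-8-[(2R)-4-(bromomethyl)-5-oxo-2,5-dihydrofuran-2-yl]-3,7-dimethylocta-3,7-dienal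
Conditions: PhI(OCOCF3)2 (1.5 equiv), MeCN/H2O (9:1), 0 °C, 10 min
Reagents that add atoms: water O
Why: Stork–Zhao oxidative dithiane hydrolysis unmasks the C8 aldehyde in minutes without base, which spares the allylic bromide and butenolide and leaves the β,γ-olefin unconjugated.

Step 10
Reactants: 16 (3E,7Z)-8-[(2R)-4-(bromomethyl)-5-oxo-2,5-dihydrofuran-2-yl]-3,7-dimethylocta-3,7-dienal
Product: 18 (3aR,4S,6E,10Z,11aR)-4-hydroxy-6,10-dimethyl-3-methylidene-3a,4,5,8,9,11a-hexahydrocyclodeca[b]furan-2(3H)-one, via allylchromium dichloride 17 (not isolated)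
Conditions: CrCl2 (8 equiv), THF/DMF (1:1), 23 °C, syringe-pump addition of 16 over 12 h, 2 mM
Reagents that add atoms: none
Why: Proposed new method: CrCl2 inserts into the allylic C–Br bond to give the 2-(alkoxycarbonyl)allyl chromium species 17, a homoenolate-type nucleophile at C7, which adds through C7 to the tethered C8 aldehyde in a chair Zimmerman–Traxler transition state and regenerates the exo-methylene; the closest known reactions are the intermolecular CrCl2/Zn allylation of aldehydes with 3-(bromomethyl)furan-2(5H)-one and the Nozaki–Hiyama–Kishi macrocyclisations that close germacranolide ten-membered rings; C7 is expected to form anti to the C6 side chain (trans-fused lactone, the less strained fusion for the eight-atom tether), and the E-locked allyl unit with C9 equatorial is expected to give the anti (8S) carbinol, which step 14 inverts.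

Step 11
Reactants: 19 angelic acid, (2Z)-2-methylbut-2-enoic acid
Product: 20 (2Z)-2-methylbut-2-en-1-ol
Conditions: LiAlH4 (1 equiv), Et2O, 0 °C
Reagents that add atoms: none
Why: Hydride reduction of the carboxylic acid gives the allylic alcohol by 1,2-reduction without touching or isomerising the Z-olefin.

Step 12
Reactants: 20 (2Z)-2-methylbut-2-en-1-ol
Product: 21 [(2R,3S)-2,3-dimethyloxiran-2-yl]methanol
Conditions: Ti(OiPr)4 (10 mol%), D-(−)-diisopropyl tartrate (12 mol%), t-BuOOH (2 equiv), 4 Å molecular sieves, CH2Cl2, −20 °C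
Reagents that add atoms: tert-butyl hydroperoxide CC(C)(C)OO
Why: Sharpless asymmetric epoxidation, in which the D-tartrate complex selects the olefin face that gives the 2R,3S epoxy alcohol and syn oxygen transfer keeps the Z relationship as a cis-oxirane, so both side-chain stereocentres are set.

Step 13
Reactants: 21 [(2R,3S)-2,3-dimethyloxiran-2-yl]methanol
Product: 22 (2S,3S)-2,3-dimethyloxirane-2-carboxylic acid
Conditions: RuCl3·xH2O (2 mol%), NaIO4 (3 equiv), CCl4/MeCN/H2O, 23 °C
Reagents that add atoms: water O (enters through the aldehyde hydrate; sodium periodate [Na+].[O-]I(=O)(=O)=O is the terminal oxidant)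
Why: Sharpless RuO4 oxidation takes the primary alcohol to the acid without opening the oxirane; the descriptor at C2 changes from R to S only because of CIP priorities.

Step 14
Reactants: 18 (3aR,4S,6E,10Z,11aR)-4-hydroxy-6,10-dimethyl-3-methylidene-3a,4,5,8,9,11a-hexahydrocyclodeca[b]furan-2(3H)-one; 22 (2S,3S)-2,3-dimethyloxirane-2-carboxylic acid
Product: 23 (3aR,4R,6E,10Z,11aR)-6,10-dimethyl-3-methylidene-2-oxo-2,3,3a,4,5,8,9,11a-octahydrocyclodeca[b]furan-4-yl (2S,3S)-2,3-dimethyloxirane-2-carboxylate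
Conditions: PPh3 (1.5 equiv), DIAD (1.5 equiv), toluene, 0 to 23 °C
Reagents that add atoms: none
Why: Mitsunobu esterification, in which the carboxylate displaces the alkoxyphosphonium by SN2 and inverts C8 from S to R while installing the ester; the acid has no α-hydrogen and its stereocentres are not involved.

Step 15
Reactants: 23 (3aR,4R,6E,10Z,11aR)-6,10-dimethyl-3-methylidene-2-oxo-2,3,3a,4,5,8,9,11a-octahydrocyclodeca[b]furan-4-yl (2S,3S)-2,3-dimethyloxirane-2-carboxylate
Product: 24 CNP0165580.1, the (1R,10R)-1,10-epoxide of 23 (6R,7R,8R; 2'S,3'S; 4Z)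
Conditions: mCPBA (1.05 equiv), CH2Cl2, 0 °C
Reagents that add atoms: 3-chloroperoxybenzoic acid OOC(=O)c1cccc(Cl)c1
Why: Prilezhaev epoxidation picks the most electron-rich olefin (the 4,5-olefin is deactivated by the allylic lactone oxygen and the methylene lactone is electron-poor); syn transfer to the E-olefin gives the trans-oxirane, and attack on the exposed outer face of the ring is expected to give 1R,10R.

**Compound list**
1 | neryl acetate | CC(=O)OC/C=C(/C)CCC=C(C)C | starting material
2 | (2Z,6E)-8-hydroxy-3,7-dimethylocta-2,6-dien-1-yl acetate | CC(=O)OC/C=C(/C)CC/C=C(\C)CO | intermediate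
3 | (2Z,6E)-8-bromo-3,7-dimethylocta-2,6-dien-1-yl acetate | CC(=O)OC/C=C(/C)CC/C=C(\C)CBr | intermediate
4 | 1,3-dithiane | C1CSCSC1 | starting material
5 | 2-lithio-1,3-dithiane | [Li]C1SCCCS1 | intermediate
6 | (2Z,6E)-8-(1,3-dithian-2-yl)-3,7-dimethylocta-2,6-dien-1-yl acetate | CC(=O)OC/C=C(/C)CC/C=C(\C)CC1SCCCS1 | intermediate
7 | (2Z,6E)-8-(1,3-dithian-2-yl)-3,7-dimethylocta-2,6-dien-1-ol | OC/C=C(/C)CC/C=C(\C)CC1SCCCS1 | intermediate
8 | (2Z,6E)-8-(1,3-dithian-2-yl)-3,7-dimethylocta-2,6-dienal | O=C/C=C(/C)CC/C=C(\C)CC1SCCCS1 | intermediate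
9 | tert-butyldimethyl(prop-2-yn-1-yloxy)silane | C#CCO[Si](C)(C)C(C)(C)C | starting material
10 | methyl{3-[(tert-butyldimethylsilyl)oxy]prop-1-yn-1-yl}zinc | C[Zn]C#CCO[Si](C)(C)C(C)(C)C | intermediate
11 | (4R,5Z,9E)-1-[(tert-butyldimethylsilyl)oxy]-11-(1,3-dithian-2-yl)-6,10-dimethylundeca-5,9-dien-2-yn-4-ol | CC(C)(C)[Si](C)(C)OCC#C[C@H](O)/C=C(/C)CC/C=C(\C)CC1SCCCS1 | intermediate
12 | sodium alkenylaluminate of 11 (five-membered oxa-aluminacycle, Al on C11, H on C7) | [Na+].COCCO[Al-]1(OCCOC)O[C@H](/C=C(/C)CC/C=C(\C)CC2SCCCS2)C=C1CO[Si](C)(C)C(C)(C)C | intermediate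
13 | (2Z,4R,5Z,9E)-1-[(tert-butyldimethylsilyl)oxy]-11-(1,3-dithian-2-yl)-2-iodo-6,10-dimethylundeca-2,5,9-trien-4-ol | CC(C)(C)[Si](C)(C)OC/C(I)=C/[C@H](O)/C=C(/C)CC/C=C(\C)CC1SCCCS1 | intermediate
14 | (5R)-3-{[(tert-butyldimethylsilyl)oxy]methyl}-5-[(1Z,5E)-7-(1,3-dithian-2-yl)-2,6-dimethylhepta-1,5-dien-1-yl]furan-2(5H)-one | CC(C)(C)[Si](C)(C)OCC1=C[C@H](OC1=O)/C=C(/C)CC/C=C(\C)CC2SCCCS2 | intermediate
15 | (5R)-3-(bromomethyl)-5-[(1Z,5E)-7-(1,3-dithian-2-yl)-2,6-dimethylhepta-1,5-dien-1-yl]furan-2(5H)-one | BrCC1=C[C@H](OC1=O)/C=C(/C)CC/C=C(\C)CC2SCCCS2 | intermediate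
16 | (3E,7Z)-8-[(2R)-4-(bromomethyl)-5-oxo-2,5-dihydrofuran-2-yl]-3,7-dimethylocta-3,7-dienal | BrCC1=C[C@H](OC1=O)/C=C(/C)CC/C=C(\C)CC=O | intermediate
17 | {[(5R)-5-[(1Z,5E)-2,6-dimethyl-8-oxoocta-1,5-dien-1-yl]-2-oxo-2,5-dihydrofuran-3-yl]methyl}chromium dichloride | Cl[Cr](Cl)CC1=C[C@H](OC1=O)/C=C(/C)CC/C=C(\C)CC=O | intermediate
18 | (3aR,4S,6E,10Z,11aR)-4-hydroxy-6,10-dimethyl-3-methylidene-3a,4,5,8,9,11a-hexahydrocyclodeca[b]furan-2(3H)-one | C=C1C(=O)O[C@@H]2/C=C(/C)CC/C=C(\C)C[C@H](O)[C@@H]12 | intermediate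
19 | angelic acid, (2Z)-2-methylbut-2-enoic acid | C/C=C(/C)C(=O)O | starting material
20 | (2Z)-2-methylbut-2-en-1-ol | C/C=C(/C)CO | intermediate
21 | [(2R,3S)-2,3-dimethyloxiran-2-yl]methanol | OC[C@@]1(C)O[C@H]1C | intermediate
22 | (2S,3S)-2,3-dimethyloxirane-2-carboxylic acid | OC(=O)[C@@]1(C)O[C@H]1C | intermediate
23 | (3aR,4R,6E,10Z,11aR)-6,10-dimethyl-3-methylidene-2-oxo-2,3,3a,4,5,8,9,11a-octahydrocyclodeca[b]furan-4-yl (2S,3S)-2,3-dimethyloxirane-2-carboxylate | C=C1C(=O)O[C@@H]2/C=C(/C)CC/C=C(\C)C[C@@H](OC(=O)[C@@]3(C)O[C@H]3C)[C@@H]12 | intermediate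
24 | CNP0165580.1, (1R,10R)-1,10-epoxy-(4Z)-germacra-4,11(13)-dien-12,6-olid-8-yl (2S,3S)-2,3-dimethyloxirane-2-carboxylate (6R,7R,8R) | C=C1C(=O)O[C@@H]2/C=C(/C)CC[C@H]3O[C@]3(C)C[C@@H](OC(=O)[C@@]3(C)O[C@H]3C)[C@@H]12 | target

**Count**
Total steps: 15. Longest linear sequence: 12 (steps 1–10, 14, 15); the side chain takes steps 11–13.

**Three steps most likely to fail, with fallbacks**

Step 10 (ring closure; risk of oligomers, cis fusion or the other C8 epimer). The fallback separates metalation from C–C bond formation. Setting out from 16, Pd(PPh3)4-catalysed stannylation with (Bu3Sn)2 gives the allylstannane aldehyde F1. BF3·OEt2 at −78 °C and 1 mM then closes the ring through an open antiperiplanar SE2' transition state, which is syn-selective for this E-locked allyl unit and should give the 8R-alcohol F2 directly. F2 needs no inversion and is acylated with 22 (2,4,6-trichlorobenzoyl chloride, Et3N, DMAP, toluene), which comes back to the route at 23. If the chromium closure itself gave the 8R alcohol, the same acylation would be used.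

Step 14 (Mitsunobu on a hindered ring carbinol; risk of elimination or retention). The fallback does activation and displacement separately. From 18, MsCl/Et3N at −20 °C gives the 8S-mesylate F3, and the caesium salt of 22 (Cs2CO3, DMF, 50 °C) displaces it with inversion, returning at 23.

Step 15 (face and site selectivity of the epoxidation). If the peracid attacks the wrong face of the 1(10)-olefin, a halohydrin route inverts the facial outcome. From 23, NBS in THF/H2O gives the (1S,10R)-bromohydrin F4: the bromonium forms on the exposed face and water opens it at tertiary C10 from the other face. Cs2CO3 in MeCN then closes the oxirane with inversion at C1, coming back at 24.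

**Further compounds**
F1 | step 10 | (3E,7Z)-3,7-dimethyl-8-{(2R)-5-oxo-4-[(tributylstannyl)methyl]-2,5-dihydrofuran-2-yl}octa-3,7-dienal | CCCC[Sn](CCCC)(CCCC)CC1=C[C@H](OC1=O)/C=C(/C)CC/C=C(\C)CC=O
F2 | step 10 | (3aR,4R,6E,10Z,11aR)-4-hydroxy-6,10-dimethyl-3-methylidene-3a,4,5,8,9,11a-hexahydrocyclodeca[b]furan-2(3H)-one | C=C1C(=O)O[C@@H]2/C=C(/C)CC/C=C(\C)C[C@@H](O)[C@@H]12
F3 | step 14 | (3aS,4S,6E,10Z,11aR)-6,10-dimethyl-3-methylidene-2-oxo-2,3,3a,4,5,8,9,11a-octahydrocyclodeca[b]furan-4-yl methanesulfonate | C=C1C(=O)O[C@@H]2/C=C(/C)CC/C=C(\C)C[C@H](OS(C)(=O)=O)[C@@H]12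
F4 | step 15 | (1S,10R)-1-bromo-10-hydroxy-1,10-dihydro derivative of 23 (germacrane numbering) | C=C1C(=O)O[C@@H]2/C=C(/C)CC[C@H](Br)[C@](C)(O)C[C@@H](OC(=O)[C@@]3(C)O[C@H]3C)[C@@H]12
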